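**Plan**

- Cuts, in retrosynthetic order: the two O-benzyl groups; C4'=C5' (Julia–Kocienski) and C2'=C3' (Wittig) of the side chain; C5–C6 of the oxane; the bond from C2 to pyridone C3; C4–C5 and C1'–C2' of the open chain; the phenyl–pyridone bond.
- Enabling feature: in the oxane (O1, C2 pyridonyl, C3 methyl, C4, C5 alkylidene, C6) C6 is a CH2 between O1 and the sp2 carbon C5, so an O1=C6H2 oxocarbenium ion can be trapped at C5 by a vinylsilane whose geometry becomes that of C5=C1'.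
- Forward: the C2–C2' chain carrying the (Z)-vinylsilane is built, joined at C2 to the metalated 1,4-bis(benzyloxy)-5-phenylpyridone, the oxane (the only ring made) is closed at C5–C6, then the chain grows by C3'–C4' and C5'–C8' and the benzyl groups come off.
- Stereochemistry: C3 from (S)-3-bromo-2-methylpropan-1-ol; C2 from a CBS reduction matched with Felkin–Anh control; 5Z from alkyne trans-hydrosilylation followed by retentive ipso-substitution; 2'E and 4'E from the Wittig and Julia–Kocienski steps; C6' from (R)-2-methylbutanoic acid.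

Key step: step 16

Remark: atoms are numbered O1, C2 (pyridonyl), C3 (methyl), C4, C5 (alkylidene), C6 in the oxane and C1'–C8' in the side chain; compounds 1, 10 and 27 are assumed to be purchasable as the single isomers named.

**Route**

Step 1
Reactants: 1 (S)-3-bromo-2-methylpropan-1-ol
Product: 2 (S)-(3-bromo-2-methylpropoxy)(tert-butyl)dimethylsilane
Conditions: TBSCl, imidazole, CH2Cl2, 0 °C → rt
Reagents that add atoms: tert-butyldimethylsilyl chloride, CC(C)(C)[Si](C)(C)Cl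
Why: Imidazole-promoted silylation of a primary alcohol, which leaves the bromide and the stereocentre untouched.

Step 2
Reactants: 2 (S)-(3-bromo-2-methylpropoxy)(tert-butyl)dimethylsilane
Product: 3 (R)-tert-butyldimethyl[(2-methylpent-4-yn-1-yl)oxy]silane
Conditions: LiC≡CH·H2NCH2CH2NH2, DMSO, 5 °C → rt
Reagents that add atoms: lithium acetylide–ethylenediamine complex, [Li]C#C.NCCN
Why: SN2 alkylation of an acetylide by a primary bromide in DMSO forms C4–C5, and the stereocentre, one carbon away from the reacting centre, is kept (the descriptor changes only by priority).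

Step 3
Reactants: 3 (R)-tert-butyldimethyl[(2-methylpent-4-yn-1-yl)oxy]silane
Product: 5 (R)-6-[(tert-butyldimethylsilyl)oxy]-5-methylhex-2-yn-1-ol, via lithium acetylide 4 (not isolated)
Conditions: n-BuLi, THF, −78 °C; (CH2O)n, −78 °C → rt
Reagents that add atoms: paraformaldehyde (as formaldehyde), C=O
Why: Deprotonation of the terminal alkyne and addition of the lithium acetylide to formaldehyde (hydroxymethylation) should give the 2-alkyn-1-ol and so add C2'.

Step 4
Reactants: 5 (R)-6-[(tert-butyldimethylsilyl)oxy]-5-methylhex-2-yn-1-ol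
Product: 6 (2Z,5R)-6-[(tert-butyldimethylsilyl)oxy]-5-methyl-3-(triethylsilyl)hex-2-en-1-ol
Conditions: Et3SiH, [Cp*Ru(MeCN)3]PF6 (2 mol %), CH2Cl2, 0 °C → rt
Reagents that add atoms: triethylsilane, CC[SiH](CC)CC
Why: Ruthenium-catalysed trans-hydrosilylation of an internal propargylic alcohol should add H and Si anti across the triple bond with silicon on the carbon distal to the hydroxyl, which places SiEt3 on C5 and cis to the CH2OH group (the Z vinylsilane).

Step 5
Reactants: 6 (2Z,5R)-6-[(tert-butyldimethylsilyl)oxy]-5-methyl-3-(triethylsilyl)hex-2-en-1-ol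
Product: 7 (2R,4Z)-1-[(tert-butyldimethylsilyl)oxy]-6-[(tert-butyldiphenylsilyl)oxy]-2-methyl-4-(triethylsilyl)hex-4-ene
Conditions: TBDPSCl, imidazole, DMF, rt
Reagents that add atoms: tert-butyldiphenylsilyl chloride, CC(C)(C)[Si](Cl)(c1ccccc1)c1ccccc1
Why: Standard silylation of the primary allylic alcohol installs a group that withstands the acid, Grignard and Lewis-acid steps that follow.

Step 6
Reactants: 7 (2R,4Z)-1-[(tert-butyldimethylsilyl)oxy]-6-[(tert-butyldiphenylsilyl)oxy]-2-methyl-4-(triethylsilyl)hex-4-ene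
Product: 8 (2R,4Z)-6-[(tert-butyldiphenylsilyl)oxy]-2-methyl-4-(triethylsilyl)hex-4-en-1-ol
Conditions: camphorsulfonic acid (10 mol %), MeOH/CH2Cl2 1:1, 0 °C
Reagents that add atoms: none
Why: Acid-catalysed methanolysis cleaves a primary TBS ether far faster than a TBDPS ether (selective desilylation), and catalytic sulfonic acid at 0 °C should not protodesilylate the vinylsilane.

Step 7
Reactants: 8 (2R,4Z)-6-[(tert-butyldiphenylsilyl)oxy]-2-methyl-4-(triethylsilyl)hex-4-en-1-ol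
Product: 9 (2R,4Z)-6-[(tert-butyldiphenylsilyl)oxy]-2-methyl-4-(triethylsilyl)hex-4-enal
Conditions: PhI(OAc)2, TEMPO (10 mol %), CH2Cl2, rt; used at once
Reagents that add atoms: none
Why: Nitroxyl-catalysed oxidation of a primary alcohol stops at the aldehyde under nearly neutral conditions, so the alpha stereocentre should survive if the aldehyde is used without chromatography.

Step 8
Reactants: 10 5-bromo-2,4-dichloropyridine
Product: 11 2,4-bis(benzyloxy)-5-bromopyridine
Conditions: NaH, BnOH, DMF, 0 → 100 °C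
Reagents that add atoms: benzyl alcohol (as its sodium salt), OCc1ccccc1
Why: Double nucleophilic aromatic substitution, in which the chlorides at positions 2 and 4 are activated by the ring nitrogen while the 5-bromide is not.

Step 9
Reactants: 11 2,4-bis(benzyloxy)-5-bromopyridine
Product: 12 2,4-bis(benzyloxy)-5-phenylpyridine
Conditions: PhB(OH)2, Pd(PPh3)4 (5 mol %), K2CO3, dioxane/H2O, 90 °C
Reagents that add atoms: phenylboronic acid, OB(O)c1ccccc1
Why: Suzuki–Miyaura coupling at the only carbon–halogen bond left in the molecule.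

Step 10
Reactants: 12 2,4-bis(benzyloxy)-5-phenylpyridine
Product: 14 1,4-bis(benzyloxy)-5-phenylpyridin-2(1H)-one, via pyridine N-oxide 13 (not isolated)
Conditions: mCPBA, CH2Cl2, 0 °C → rt; aq NaHCO3 wash, solvent exchange; PhMe, 110 °C
Reagents that add atoms: 3-chloroperoxybenzoic acid, OOC(=O)c1cccc(Cl)c1
Why: Peracid N-oxidation of the 4-alkoxy-activated pyridine followed by the known thermal oxygen-to-oxygen benzyl shift of 2-benzyloxypyridine N-oxides should give the N-benzyloxy-2-pyridone.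

Step 11
Reactants: 14 1,4-bis(benzyloxy)-5-phenylpyridin-2(1H)-one
Product: 15 1,4-bis(benzyloxy)-3-iodo-5-phenylpyridin-2(1H)-one
Conditions: N-iodosuccinimide, MeCN, rt, dark
Reagents that add atoms: N-iodosuccinimide, O=C1CCC(=O)N1I
Why: Electrophilic iodination at C3, the nucleophilic carbon between the C4 enol ether and the C2 carbonyl, with the other nucleophilic position (C5) blocked by phenyl.

Step 12
Reactants: 15 1,4-bis(benzyloxy)-3-iodo-5-phenylpyridin-2(1H)-one; 9 (2R,4Z)-6-[(tert-butyldiphenylsilyl)oxy]-2-methyl-4-(triethylsilyl)hex-4-enal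
Product: 17 1,4-bis(benzyloxy)-3-[(1RS,2R,4Z)-6-(tert-butyldiphenylsilyloxy)-1-hydroxy-2-methyl-4-(triethylsilyl)hex-4-en-1-yl]-5-phenylpyridin-2(1H)-one, via arylmagnesium chloride 16 (not isolated)
Conditions: i-PrMgCl·LiCl, THF, −40 °C; then 9, −40 → 0 °C
Reagents that add atoms: none
Why: Iodine–magnesium exchange at low temperature gives the C3 Grignard reagent without attack on the N–O bond or the benzylic hydrogens, and its 1,2-addition to the aldehyde forms the C2–pyridone bond; the carbinol configuration is not controlled here and is erased in step 13.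

Step 13
Reactants: 17 1,4-bis(benzyloxy)-3-[(1RS,2R,4Z)-6-(tert-butyldiphenylsilyloxy)-1-hydroxy-2-methyl-4-(triethylsilyl)hex-4-en-1-yl]-5-phenylpyridin-2(1H)-one
Product: 18 1,4-bis(benzyloxy)-3-[(2R,4Z)-6-(tert-butyldiphenylsilyloxy)-2-methyl-4-(triethylsilyl)hex-4-enoyl]-5-phenylpyridin-2(1H)-one
Conditions: Dess–Martin periodinane, NaHCO3, CH2Cl2, 0 °C → rt
Reagents that add atoms: none
Why: Dess–Martin oxidation converts the hindered secondary alcohol into the aryl ketone under buffered, non-enolising conditions, so the alpha-methyl centre should be kept.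

Step 14
Reactants: 18 1,4-bis(benzyloxy)-3-[(2R,4Z)-6-(tert-butyldiphenylsilyloxy)-2-methyl-4-(triethylsilyl)hex-4-enoyl]-5-phenylpyridin-2(1H)-one
Product: 19 1,4-bis(benzyloxy)-3-[(1R,2R,4Z)-6-(tert-butyldiphenylsilyloxy)-1-hydroxy-2-methyl-4-(triethylsilyl)hex-4-en-1-yl]-5-phenylpyridin-2(1H)-one
Conditions: 2-methyl-CBS-oxazaborolidine (1 equiv, enantiomer giving (1R,2R)-19), catecholborane, PhMe, −78 → −40 °C
Reagents that add atoms: none
Why: In this Corey–Bakshi–Shibata reduction the chosen oxazaborolidine enantiomer should deliver hydride to the face that gives the (R)-carbinol with the pyridonyl as the large group, Felkin–Anh control by the neighbouring methyl-bearing centre (hydride anti to the CH2 branch) favours the same 1,2-anti isomer, and catecholborane reduces the ketone in the 1,2 sense without touching the vinylsilane or the pyridone.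

Step 15
Reactants: 19 1,4-bis(benzyloxy)-3-[(1R,2R,4Z)-6-(tert-butyldiphenylsilyloxy)-1-hydroxy-2-methyl-4-(triethylsilyl)hex-4-en-1-yl]-5-phenylpyridin-2(1H)-one
Product: 20 1,4-bis(benzyloxy)-3-[(1R,2R,4Z)-6-(tert-butyldiphenylsilyloxy)-1-[(2-methoxyethoxy)methoxy]-2-methyl-4-(triethylsilyl)hex-4-en-1-yl]-5-phenylpyridin-2(1H)-one
Conditions: MEMCl, i-Pr2NEt, Bu4NI (cat.), ClCH2CH2Cl, 50 °C
Reagents that add atoms: 2-methoxyethoxymethyl chloride, COCCOCCl
Why: Alkylation of the hindered secondary alcohol with an alpha-chloro ether and a hindered amine base, helped by iodide catalysis, gives the formaldehyde acetal that carries the future C6.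

Step 16
Reactants: 20 1,4-bis(benzyloxy)-3-[(1R,2R,4Z)-6-(tert-butyldiphenylsilyloxy)-1-[(2-methoxyethoxy)methoxy]-2-methyl-4-(triethylsilyl)hex-4-en-1-yl]-5-phenylpyridin-2(1H)-one
Product: 23 1,4-bis(benzyloxy)-3-[(2R,3R,5Z)-5-[2-(tert-butyldiphenylsilyloxy)ethylidene]-3-methyloxan-2-yl]-5-phenylpyridin-2(1H)-one, via oxocarbenium ion 21 (not isolated), via beta-silyl cation 22 (not isolated)
Conditions: SnCl4 (3 equiv), 2,6-di-tert-butyl-4-methylpyridine (0.3 equiv), CH2Cl2, −78 → −20 °C; aq NaHCO3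
Reagents that add atoms: none
Why: SnCl4 binds both ether oxygens of the MEM group and expels 2-methoxyethoxide to give the O1=C6H2 oxocarbenium ion 21, whose carbon C6 attacks the silicon-bearing alkene carbon C5; the cation 22 so formed at C1', stabilised by the beta C–Si bond, then loses the silyl group to chloride. The closest known reaction type is the acetal-initiated, vinylsilane-terminated cyclisation of alkoxymethyl ethers of vinylsilane alcohols to 3-alkylidene oxanes. The oxane closes in a six-membered mode that is exo with respect to the vinylsilane double bond and endo with respect to the C=O+ bond, through a chair in which the C2 pyridonyl and C3 methyl groups are equatorial. No stereocentre is created: C2 and C3 are carried in, and the C5=C1' geometry follows from the vinylsilane because the cation loses silicon after a least-motion rotation, so C6 takes the place of silicon with retention and C2', cis to silicon in 20, ends cis to C6 (5Z). The step needs the acetal to ionise in preference to the benzylic C2–O bond and silicon to leave faster than the C5–C1' bond rotates; bidentate binding of SnCl4 to the MEM group, complexation of the pyridone carbonyl (which makes the ring electron-poor) and the low temperature should secure the first, and the C–Si hyperconjugation together with the absence of further conjugation at C1' (a CH2OSi group, not a diene) the second.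

Step 17
Reactants: 23 1,4-bis(benzyloxy)-3-[(2R,3R,5Z)-5-[2-(tert-butyldiphenylsilyloxy)ethylidene]-3-methyloxan-2-yl]-5-phenylpyridin-2(1H)-one
Product: 24 1,4-bis(benzyloxy)-3-[(2R,3R,5Z)-5-(2-hydroxyethylidene)-3-methyloxan-2-yl]-5-phenylpyridin-2(1H)-one
Conditions: Bu4NF, AcOH, THF, 0 °C → rt
Reagents that add atoms: none
Why: Fluoride-induced cleavage of the silyl ether, buffered with acetic acid so that the N-benzyloxy pyridone does not meet a strong base.

Step 18
Reactants: 24 1,4-bis(benzyloxy)-3-[(2R,3R,5Z)-5-(2-hydroxyethylidene)-3-methyloxan-2-yl]-5-phenylpyridin-2(1H)-one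
Product: 25 1,4-bis(benzyloxy)-3-[(2R,3R,5Z)-3-methyl-5-(2-oxoethylidene)oxan-2-yl]-5-phenylpyridin-2(1H)-one
Conditions: MnO2, CH2Cl2, rt
Reagents that add atoms: none
Why: MnO2 oxidises the allylic alcohol selectively to the enal under neutral, heterogeneous conditions, so the Z geometry of the exocyclic alkene should survive.

Step 19
Reactants: 25 1,4-bis(benzyloxy)-3-[(2R,3R,5Z)-3-methyl-5-(2-oxoethylidene)oxan-2-yl]-5-phenylpyridin-2(1H)-one
Product: 26 1,4-bis(benzyloxy)-3-[(2R,3R,5Z)-3-methyl-5-[(2E)-4-oxobut-2-en-1-ylidene]oxan-2-yl]-5-phenylpyridin-2(1H)-one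
Conditions: Ph3P=CHCHO, PhMe, 70 °C
Reagents that add atoms: (triphenylphosphoranylidene)acetaldehyde, O=CC=P(c1ccccc1)(c1ccccc1)c1ccccc1
Why: Wittig reaction of the enal with the formyl-stabilised ylide should give the E alkene C2'=C3', and the dienal product is less electrophilic than the enal, which limits a second homologation.

Step 20
Reactants: 27 (R)-2-methylbutanoic acid
Product: 28 (R)-2-methylbutan-1-ol
Conditions: LiAlH4, Et2O, 0 °C → rt
Reagents that add atoms: none
Why: Hydride reduction of the carboxylic acid proceeds through the carboxylate, which is not enolised, so the stereocentre is kept.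

Step 21
Reactants: 28 (R)-2-methylbutan-1-ol
Product: 29 5-{[(2R)-2-methylbutyl]sulfanyl}-1-phenyl-1H-tetrazole
Conditions: 1-phenyl-1H-tetrazole-5-thiol, PPh3, DIAD, THF, 0 °C → rt
Reagents that add atoms: 1-phenyl-1H-tetrazole-5-thiol, Sc1nnnn1-c1ccccc1
Why: Mitsunobu thioetherification at the primary carbon, with the stereocentre not involved.

Step 22
Reactants: 29 5-{[(2R)-2-methylbutyl]sulfanyl}-1-phenyl-1H-tetrazole
Product: 30 5-{[(2R)-2-methylbutyl]sulfonyl}-1-phenyl-1H-tetrazole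
Conditions: (NH4)6Mo7O24·4H2O (10 mol %), 30% H2O2, EtOH, 0 °C → rt
Reagents that add atoms: hydrogen peroxide, OO
Why: Molybdate-catalysed oxidation of the sulfide to the sulfone, the usual way to phenyltetrazolyl sulfones.

Step 23
Reactants: 30 5-{[(2R)-2-methylbutyl]sulfonyl}-1-phenyl-1H-tetrazole; 26 1,4-bis(benzyloxy)-3-[(2R,3R,5Z)-3-methyl-5-[(2E)-4-oxobut-2-en-1-ylidene]oxan-2-yl]-5-phenylpyridin-2(1H)-one
Product: 32 1,4-bis(benzyloxy)-3-[(2R,3R,5Z)-3-methyl-5-[(2E,4E,6R)-6-methylocta-2,4-dien-1-ylidene]oxan-2-yl]-5-phenylpyridin-2(1H)-one, via potassium sulfonyl carbanion 31 (not isolated)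
Conditions: KN(SiMe3)2, DME, −60 °C; then 26, −60 °C → rt
Reagents that add atoms: none
Why: In this Julia–Kocienski olefination the metalated sulfone adds to the dienal and Smiles rearrangement with loss of SO2 and the tetrazololate forms C4'=C5', for which the potassium/DME variant of an alkyl phenyltetrazolyl sulfone is expected to favour E, while C6', beta to the sulfone, cannot epimerise.

Step 24
Reactants: 32 1,4-bis(benzyloxy)-3-[(2R,3R,5Z)-3-methyl-5-[(2E,4E,6R)-6-methylocta-2,4-dien-1-ylidene]oxan-2-yl]-5-phenylpyridin-2(1H)-one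
Product: 33 1,4-dihydroxy-3-[(2R,3R,5Z)-3-methyl-5-[(2E,4E,6R)-6-methylocta-2,4-dien-1-ylidene]oxan-2-yl]-5-phenylpyridin-2(1H)-one
Conditions: BCl3, C6HMe5, CH2Cl2, −78 °C; MeOH quench at −78 °C
Reagents that add atoms: none
Why: Lewis-acid debenzylation of both O-benzyl groups with pentamethylbenzene as a non-basic trap for the benzyl cations (Friedel–Crafts capture) works at −78 °C and avoids hydrogenolysis, which the triene would not survive.

**Compound list**

1 | (S)-3-bromo-2-methylpropan-1-ol | BrC[C@@H](C)CO | starting material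
2 | (S)-(3-bromo-2-methylpropoxy)(tert-butyl)dimethylsilane | BrC[C@@H](C)CO[Si](C)(C)C(C)(C)C | intermediate
3 | (R)-tert-butyldimethyl[(2-methylpent-4-yn-1-yl)oxy]silane | C#CC[C@@H](C)CO[Si](C)(C)C(C)(C)C | intermediate
4 | lithium acetylide of 3 (not isolated) | [Li]C#CC[C@@H](C)CO[Si](C)(C)C(C)(C)C | intermediate
5 | (R)-6-[(tert-butyldimethylsilyl)oxy]-5-methylhex-2-yn-1-ol | OCC#CC[C@@H](C)CO[Si](C)(C)C(C)(C)C | intermediate
6 | (2Z,5R)-6-[(tert-butyldimethylsilyl)oxy]-5-methyl-3-(triethylsilyl)hex-2-en-1-ol | OC/C=C(\[Si](CC)(CC)CC)C[C@@H](C)CO[Si](C)(C)C(C)(C)C | intermediate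
7 | (2R,4Z)-1-[(tert-butyldimethylsilyl)oxy]-6-[(tert-butyldiphenylsilyl)oxy]-2-methyl-4-(triethylsilyl)hex-4-ene | CC(C)(C)[Si](c1ccccc1)(c1ccccc1)OC/C=C(\[Si](CC)(CC)CC)C[C@@H](C)CO[Si](C)(C)C(C)(C)C | intermediate
8 | (2R,4Z)-6-[(tert-butyldiphenylsilyl)oxy]-2-methyl-4-(triethylsilyl)hex-4-en-1-ol | CC(C)(C)[Si](c1ccccc1)(c1ccccc1)OC/C=C(\[Si](CC)(CC)CC)C[C@@H](C)CO | intermediate
9 | (2R,4Z)-6-[(tert-butyldiphenylsilyl)oxy]-2-methyl-4-(triethylsilyl)hex-4-enal | CC(C)(C)[Si](c1ccccc1)(c1ccccc1)OC/C=C(\[Si](CC)(CC)CC)C[C@@H](C)C=O | intermediate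
10 | 5-bromo-2,4-dichloropyridine | Clc1cc(Cl)c(Br)cn1 | starting material
11 | 2,4-bis(benzyloxy)-5-bromopyridine | Brc1cnc(OCc2ccccc2)cc1OCc1ccccc1 | intermediate
12 | 2,4-bis(benzyloxy)-5-phenylpyridine | c1ccc(-c2cnc(OCc3ccccc3)cc2OCc2ccccc2)cc1 | intermediate
13 | 2,4-bis(benzyloxy)-5-phenylpyridine 1-oxide (not isolated) | [O-][n+]1cc(-c2ccccc2)c(OCc2ccccc2)cc1OCc1ccccc1 | intermediate
14 | 1,4-bis(benzyloxy)-5-phenylpyridin-2(1H)-one | O=c1cc(OCc2ccccc2)c(-c2ccccc2)cn1OCc1ccccc1 | intermediate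
15 | 1,4-bis(benzyloxy)-3-iodo-5-phenylpyridin-2(1H)-one | O=c1c(I)c(OCc2ccccc2)c(-c2ccccc2)cn1OCc1ccccc1 | intermediate
16 | [1,4-bis(benzyloxy)-2-oxo-5-phenyl-1,2-dihydropyridin-3-yl]magnesium chloride (not isolated) | O=c1c([Mg]Cl)c(OCc2ccccc2)c(-c2ccccc2)cn1OCc1ccccc1 | intermediate
17 | 1,4-bis(benzyloxy)-3-[(1RS,2R,4Z)-6-(tert-butyldiphenylsilyloxy)-1-hydroxy-2-methyl-4-(triethylsilyl)hex-4-en-1-yl]-5-phenylpyridin-2(1H)-one, both carbinol epimers | CC(C)(C)[Si](c1ccccc1)(c1ccccc1)OC/C=C(\[Si](CC)(CC)CC)C[C@@H](C)C(O)c1c(OCc2ccccc2)c(-c2ccccc2)cn(OCc2ccccc2)c1=O | intermediate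
18 | 1,4-bis(benzyloxy)-3-[(2R,4Z)-6-(tert-butyldiphenylsilyloxy)-2-methyl-4-(triethylsilyl)hex-4-enoyl]-5-phenylpyridin-2(1H)-one | CC(C)(C)[Si](c1ccccc1)(c1ccccc1)OC/C=C(\[Si](CC)(CC)CC)C[C@@H](C)C(=O)c1c(OCc2ccccc2)c(-c2ccccc2)cn(OCc2ccccc2)c1=O | intermediate
19 | 1,4-bis(benzyloxy)-3-[(1R,2R,4Z)-6-(tert-butyldiphenylsilyloxy)-1-hydroxy-2-methyl-4-(triethylsilyl)hex-4-en-1-yl]-5-phenylpyridin-2(1H)-one | CC(C)(C)[Si](c1ccccc1)(c1ccccc1)OC/C=C(\[Si](CC)(CC)CC)C[C@@H](C)[C@@H](O)c1c(OCc2ccccc2)c(-c2ccccc2)cn(OCc2ccccc2)c1=O | intermediate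
20 | 1,4-bis(benzyloxy)-3-[(1R,2R,4Z)-6-(tert-butyldiphenylsilyloxy)-1-[(2-methoxyethoxy)methoxy]-2-methyl-4-(triethylsilyl)hex-4-en-1-yl]-5-phenylpyridin-2(1H)-one | CC(C)(C)[Si](c1ccccc1)(c1ccccc1)OC/C=C(\[Si](CC)(CC)CC)C[C@@H](C)[C@@H](OCOCCOC)c1c(OCc2ccccc2)c(-c2ccccc2)cn(OCc2ccccc2)c1=O | intermediate
21 | O-methylene oxocarbenium ion from 20 (not isolated) | CC(C)(C)[Si](c1ccccc1)(c1ccccc1)OC/C=C(\[Si](CC)(CC)CC)C[C@@H](C)[C@@H]([O+]=C)c1c(OCc2ccccc2)c(-c2ccccc2)cn(OCc2ccccc2)c1=O | intermediate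
22 | ring-closed C1' cation beta to silicon (not isolated) | CC(C)(C)[Si](c1ccccc1)(c1ccccc1)OC[CH+]C1([Si](CC)(CC)CC)CO[C@@H](c2c(OCc3ccccc3)c(-c3ccccc3)cn(OCc3ccccc3)c2=O)[C@H](C)C1 | intermediate
23 | 1,4-bis(benzyloxy)-3-[(2R,3R,5Z)-5-[2-(tert-butyldiphenylsilyloxy)ethylidene]-3-methyloxan-2-yl]-5-phenylpyridin-2(1H)-one | CC(C)(C)[Si](c1ccccc1)(c1ccccc1)OC/C=C1\CO[C@@H](c2c(OCc3ccccc3)c(-c3ccccc3)cn(OCc3ccccc3)c2=O)[C@H](C)C1 | intermediate
24 | 1,4-bis(benzyloxy)-3-[(2R,3R,5Z)-5-(2-hydroxyethylidene)-3-methyloxan-2-yl]-5-phenylpyridin-2(1H)-one | OC/C=C1\CO[C@@H](c2c(OCc3ccccc3)c(-c3ccccc3)cn(OCc3ccccc3)c2=O)[C@H](C)C1 | intermediate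
25 | 1,4-bis(benzyloxy)-3-[(2R,3R,5Z)-3-methyl-5-(2-oxoethylidene)oxan-2-yl]-5-phenylpyridin-2(1H)-one | O=C/C=C1\CO[C@@H](c2c(OCc3ccccc3)c(-c3ccccc3)cn(OCc3ccccc3)c2=O)[C@H](C)C1 | intermediate
26 | 1,4-bis(benzyloxy)-3-[(2R,3R,5Z)-3-methyl-5-[(2E)-4-oxobut-2-en-1-ylidene]oxan-2-yl]-5-phenylpyridin-2(1H)-one | O=C/C=C/C=C1\CO[C@@H](c2c(OCc3ccccc3)c(-c3ccccc3)cn(OCc3ccccc3)c2=O)[C@H](C)C1 | intermediate
27 | (R)-2-methylbutanoic acid | CC[C@@H](C)C(=O)O | starting material
28 | (R)-2-methylbutan-1-ol | CC[C@@H](C)CO | intermediate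
29 | 5-{[(2R)-2-methylbutyl]sulfanyl}-1-phenyl-1H-tetrazole | CC[C@@H](C)CSc1nnnn1-c1ccccc1 | intermediate
30 | 5-{[(2R)-2-methylbutyl]sulfonyl}-1-phenyl-1H-tetrazole | CC[C@@H](C)CS(=O)(=O)c1nnnn1-c1ccccc1 | intermediate
31 | potassium alpha-sulfonyl carbanion of 30 (not isolated) | CC[C@@H](C)[CH-]S(=O)(=O)c1nnnn1-c1ccccc1.[K+] | intermediate
32 | 1,4-bis(benzyloxy)-3-[(2R,3R,5Z)-3-methyl-5-[(2E,4E,6R)-6-methylocta-2,4-dien-1-ylidene]oxan-2-yl]-5-phenylpyridin-2(1H)-one | CC[C@@H](C)/C=C/C=C/C=C1\CO[C@@H](c2c(OCc3ccccc3)c(-c3ccccc3)cn(OCc3ccccc3)c2=O)[C@H](C)C1 | intermediate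
33 | 1,4-dihydroxy-3-[(2R,3R,5Z)-3-methyl-5-[(2E,4E,6R)-6-methylocta-2,4-dien-1-ylidene]oxan-2-yl]-5-phenylpyridin-2(1H)-one (CNP0190742.3) | CC[C@@H](C)/C=C/C=C/C=C1\CO[C@@H](c2c(O)c(-c3ccccc3)cn(O)c2=O)[C@H](C)C1 | target

**Count and risks**

Total step count: 24. Longest linear sequence: 17 steps (steps 1–7, 12–19, 23 and 24, from compound 1).

Steps most likely to fail:

1. Step 16. What may go wrong is mis-directed ionisation: SnCl4 may cleave the benzylic C2–O bond or a benzyl ether instead of the acetal, and HCl from traces of water may protodesilylate the vinylsilane before the ring closes. A slow ring closure would also give the C1' cation time to rotate and erode the alkene geometry. The fallback keeps the C5–C6 closure but reaches the same oxocarbenium ion by a thiophilic route. Setting out from 19, Pummerer-type etherification (DMSO, Ac2O, AcOH, rt) would give the methylthiomethyl ether F1. Dimethyl(methylthio)sulfonium tetrafluoroborate with 2,6-di-tert-butyl-4-methylpyridine in CH2Cl2 at −78 °C attacks only sulfur and releases oxocarbenium ion 21 without any hard Lewis acid. After closure onto the vinylsilane and loss of silicon to fluoride, the sequence comes back to the route at 23.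

2. Step 24. What may go wrong is acid-induced isomerisation or oligomerisation of the triene, or opening of the ring ether (allylic at C6, benzylic at C2) by BCl3 before both benzyl groups are gone. The fallback moves the debenzylation ahead of the triene and ends with a neutral deprotection. Setting out from 23, BCl3 and C6HMe5 at −78 °C would give the dihydroxypyridone F2, and allyl bromide with K2CO3 in DMF the bis(allyl ether) F3 (C-allylation is blocked because pyridone C3 is substituted). Bu4NF/AcOH then gives the allylic alcohol F4, MnO2 the enal F5, Ph3P=CHCHO the dienal F6, and Julia–Kocienski olefination with 30 the bis(allyl) triene F7. Pd(PPh3)4 with morpholine in THF at rt removes both allyl groups and comes back to the route at 33.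

3. Step 14. What may go wrong is poor facial selectivity, because the twisted, doubly ortho-substituted pyridonyl group may not be read as the large substituent by the catalyst and the Felkin–Anh bias of a methyl against a CH2 branch is modest; the hindered ketone may also react slowly. The fallback sets C2 and C3 together under reagent control and builds the vinylsilane afterwards. Setting out from 15, iodine–magnesium exchange (i-PrMgCl·LiCl) and DMF would give the aldehyde F8. Brown crotylboration with the (E)-crotyldiisopinocampheylborane antipode that gives the (1R,2R) adduct (−78 °C, then NaOH/H2O2) gives the anti homoallylic alcohol F9, and MEMCl/i-Pr2NEt the acetal F10. Hydroboration with 9-BBN and NaOH/H2O2 gives the primary alcohol F11, Dess–Martin oxidation the aldehyde F12, and Ohira–Bestmann homologation (dimethyl (1-diazo-2-oxopropyl)phosphonate, K2CO3, MeOH) the terminal alkyne F13. Magnesiation of the alkyne (i-PrMgCl·LiCl) and paraformaldehyde give the propargylic alcohol F14, and trans-hydrosilylation as in step 4 gives the vinylsilane alcohol F15. TBDPSCl/imidazole then comes back to the route at 20.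

**Further compounds**

F1 | step 16 | 1,4-bis(benzyloxy)-3-[(1R,2R,4Z)-6-(tert-butyldiphenylsilyloxy)-2-methyl-1-[(methylsulfanyl)methoxy]-4-(triethylsilyl)hex-4-en-1-yl]-5-phenylpyridin-2(1H)-one | CC(C)(C)[Si](c1ccccc1)(c1ccccc1)OC/C=C(\[Si](CC)(CC)CC)C[C@@H](C)[C@@H](OCSC)c1c(OCc2ccccc2)c(-c2ccccc2)cn(OCc2ccccc2)c1=O
F2 | step 24 | 3-[(2R,3R,5Z)-5-[2-(tert-butyldiphenylsilyloxy)ethylidene]-3-methyloxan-2-yl]-1,4-dihydroxy-5-phenylpyridin-2(1H)-one | CC(C)(C)[Si](c1ccccc1)(c1ccccc1)OC/C=C1\CO[C@@H](c2c(O)c(-c3ccccc3)cn(O)c2=O)[C@H](C)C1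
F3 | step 24 | 1,4-bis(allyloxy)-3-[(2R,3R,5Z)-5-[2-(tert-butyldiphenylsilyloxy)ethylidene]-3-methyloxan-2-yl]-5-phenylpyridin-2(1H)-one | CC(C)(C)[Si](c1ccccc1)(c1ccccc1)OC/C=C1\CO[C@@H](c2c(OCC=C)c(-c3ccccc3)cn(OCC=C)c2=O)[C@H](C)C1
F4 | step 24 | 1,4-bis(allyloxy)-3-[(2R,3R,5Z)-5-(2-hydroxyethylidene)-3-methyloxan-2-yl]-5-phenylpyridin-2(1H)-one | OC/C=C1\CO[C@@H](c2c(OCC=C)c(-c3ccccc3)cn(OCC=C)c2=O)[C@H](C)C1
F5 | step 24 | 1,4-bis(allyloxy)-3-[(2R,3R,5Z)-3-methyl-5-(2-oxoethylidene)oxan-2-yl]-5-phenylpyridin-2(1H)-one | O=C/C=C1\CO[C@@H](c2c(OCC=C)c(-c3ccccc3)cn(OCC=C)c2=O)[C@H](C)C1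
F6 | step 24 | 1,4-bis(allyloxy)-3-[(2R,3R,5Z)-3-methyl-5-[(2E)-4-oxobut-2-en-1-ylidene]oxan-2-yl]-5-phenylpyridin-2(1H)-one | O=C/C=C/C=C1\CO[C@@H](c2c(OCC=C)c(-c3ccccc3)cn(OCC=C)c2=O)[C@H](C)C1
F7 | step 24 | 1,4-bis(allyloxy)-3-[(2R,3R,5Z)-3-methyl-5-[(2E,4E,6R)-6-methylocta-2,4-dien-1-ylidene]oxan-2-yl]-5-phenylpyridin-2(1H)-one | CC[C@@H](C)/C=C/C=C/C=C1\CO[C@@H](c2c(OCC=C)c(-c3ccccc3)cn(OCC=C)c2=O)[C@H](C)C1
F8 | step 14 | 1,4-bis(benzyloxy)-2-oxo-5-phenyl-1,2-dihydropyridine-3-carbaldehyde | O=Cc1c(OCc2ccccc2)c(-c2ccccc2)cn(OCc2ccccc2)c1=O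
F9 | step 14 | 1,4-bis(benzyloxy)-3-[(1R,2R)-1-hydroxy-2-methylbut-3-en-1-yl]-5-phenylpyridin-2(1H)-one | C=C[C@@H](C)[C@@H](O)c1c(OCc2ccccc2)c(-c2ccccc2)cn(OCc2ccccc2)c1=O
F10 | step 14 | 1,4-bis(benzyloxy)-3-[(1R,2R)-1-[(2-methoxyethoxy)methoxy]-2-methylbut-3-en-1-yl]-5-phenylpyridin-2(1H)-one | C=C[C@@H](C)[C@@H](OCOCCOC)c1c(OCc2ccccc2)c(-c2ccccc2)cn(OCc2ccccc2)c1=O
F11 | step 14 | 1,4-bis(benzyloxy)-3-[(1R,2R)-4-hydroxy-1-[(2-methoxyethoxy)methoxy]-2-methylbutyl]-5-phenylpyridin-2(1H)-one | OCC[C@@H](C)[C@@H](OCOCCOC)c1c(OCc2ccccc2)c(-c2ccccc2)cn(OCc2ccccc2)c1=O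
F12 | step 14 | 1,4-bis(benzyloxy)-3-[(1R,2R)-1-[(2-methoxyethoxy)methoxy]-2-methyl-4-oxobutyl]-5-phenylpyridin-2(1H)-one | O=CC[C@@H](C)[C@@H](OCOCCOC)c1c(OCc2ccccc2)c(-c2ccccc2)cn(OCc2ccccc2)c1=O
F13 | step 14 | 1,4-bis(benzyloxy)-3-[(1R,2R)-1-[(2-methoxyethoxy)methoxy]-2-methylpent-4-yn-1-yl]-5-phenylpyridin-2(1H)-one | C#CC[C@@H](C)[C@@H](OCOCCOC)c1c(OCc2ccccc2)c(-c2ccccc2)cn(OCc2ccccc2)c1=O
F14 | step 14 | 1,4-bis(benzyloxy)-3-[(1R,2R)-6-hydroxy-1-[(2-methoxyethoxy)methoxy]-2-methylhex-4-yn-1-yl]-5-phenylpyridin-2(1H)-one | OCC#CC[C@@H](C)[C@@H](OCOCCOC)c1c(OCc2ccccc2)c(-c2ccccc2)cn(OCc2ccccc2)c1=O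
F15 | step 14 | 1,4-bis(benzyloxy)-3-[(1R,2R,4Z)-6-hydroxy-1-[(2-methoxyethoxy)methoxy]-2-methyl-4-(triethylsilyl)hex-4-en-1-yl]-5-phenylpyridin-2(1H)-one | OC/C=C(\[Si](CC)(CC)CC)C[C@@H](C)[C@@H](OCOCCOC)c1c(OCc2ccccc2)c(-c2ccccc2)cn(OCc2ccccc2)c1=O
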